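**Plan**

- Lignan numbering: C7/C7' are benzylic, C8 is the carbinol, C8' the ring-fusion CH, C9/C9' the OCH2 carbons; ring A = O–C7'–C8'–C8–C9, ring B = O–C7–C8–C8'–C9'.
- Retrosynthesis: cut C7'–O and C8'–H (ring A, through a C8' iodide), then C7–O(9') and C8–O (ring B) to reach an achiral, twofold-symmetric dienediol; then cut the central C8–C8' bond (alkenyl bromide homocoupling) and both C7=C8 bonds (Wittig) back to vanillin.
- Enabling feature: C7 (benzylic ether carbon of ring B) and C8 (tertiary OH) carry vicinal oxygens, the pattern of an opened 2,3-epoxy alcohol, and the skeleton is otherwise twofold symmetric about C8–C8'. Both oxygens can therefore be introduced at one allylic alcohol unit of an (E,E)-2,3-bis(arylmethylidene)butane-1,4-diol.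
- Forward: chain assembly (steps 1–4), ring B by epoxidation and 5-endo epoxide opening (step 5), ring A by iodoetherification (step 6), then deiodination and desilylation.
- Stereochemistry: C8 from the complex of Ti(OiPr)4 with L-(+)-diisopropyl tartrate (reagent control); C7 by inversion on epoxide opening; C7' by anti iodoetherification of the exocyclic (Z)-alkene; C8' by the enforced cis ring fusion in the radical reduction.

Key step: step 5

Remark: Ar = 4-(tert-butyldimethylsilyloxy)-3-methoxyphenyl throughout; ethyl bromo(triphenylphosphoranylidene)acetate is assumed to be purchasable; L-(+)-DIPT is diisopropyl (2R,3R)-tartrate.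

**Step 1**
Reactants: 1 vanillin (4-hydroxy-3-methoxybenzaldehyde)
Product: 2 4-(tert-butyldimethylsilyloxy)-3-methoxybenzaldehyde
Conditions: TBSCl (1.1 equiv), imidazole (2 equiv), DMF, rt
Reagents that add atoms: tert-butyldimethylsilyl chloride, CC(C)(C)[Si](C)(C)Cl
Why: Imidazole-promoted silylation of the phenol masks the acidic OH for the ylide, hydride, nickel and titanium steps while keeping the ring electron-rich, which steps 5 and 6 rely on.

**Step 2**
Reactants: 2 4-(tert-butyldimethylsilyloxy)-3-methoxybenzaldehyde; 3 ethyl bromo(triphenylphosphoranylidene)acetate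
Product: 4 ethyl (2Z)-2-bromo-3-Ar-prop-2-enoate
Conditions: toluene, 80 °C
Reagents that add atoms: none
Why: Wittig olefination with the ester-stabilised α-bromo ylide places the aryl group trans to the ester, as stabilised ylides generally do, and should therefore give mainly the (Z)-bromoacrylate (aryl cis to bromine), the minor (E) isomer being removed by chromatography.

**Step 3**
Reactants: 4 ethyl (2Z)-2-bromo-3-Ar-prop-2-enoate (two molecules)
Product: 5 diethyl (2E,3E)-2,3-bis(Ar-methylidene)butanedioate
Conditions: NiCl2(PPh3)2 (10 mol %), PPh3 (20 mol %), Zn dust (1.5 equiv), Et4NI (1 equiv), THF, 50 °C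
Reagents that add atoms: none
Why: Reductive homocoupling of an alkenyl bromide on zerovalent nickel (formed from NiCl2(PPh3)2 and Zn) proceeds by oxidative addition, exchange to a dialkenylnickel species and reductive elimination with retention of alkene geometry, so each aryl group stays cis to the new C8–C8' bond and the (E,E)-diene diester, also the thermodynamically preferred isomer, should result.

**Step 4**
Reactants: 5 diethyl (2E,3E)-2,3-bis(Ar-methylidene)butanedioate
Product: 6 (2E,3E)-2,3-bis(Ar-methylidene)butane-1,4-diol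
Conditions: iBu2AlH (5 equiv), CH2Cl2, −78 to 0 °C; aqueous potassium sodium tartrate work-up
Reagents that add atoms: none
Why: Ester reduction with iBu2AlH delivers hydride 1,2 to both conjugated esters and stops at the allylic alcohols, leaving the diene geometry and the aryl silyl ethers intact.

**Step 5**
Reactants: 6 (2E,3E)-2,3-bis(Ar-methylidene)butane-1,4-diol
Product: 8 (2R,3S,4Z)-2-Ar-4-(Ar-methylidene)-3-(hydroxymethyl)oxolan-3-ol, via epoxy diol 7 (not isolated)
Conditions: Ti(OiPr)4 (1.1 equiv), L-(+)-DIPT (1.3 equiv), tBuOOH (1.2 equiv, anhydrous in isooctane), 4 Å molecular sieves, CH2Cl2, −25 °C, then 0 °C; aqueous potassium sodium tartrate work-up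
Reagents that add atoms: tert-butyl hydroperoxide, CC(C)(C)OO
Why: Proposed new method: the complex formed from Ti(OiPr)4 and L-(+)-DIPT binds one allylic alkoxide of 6 together with tBuOOH and transfers oxygen to the C7=C8 face fixed by the tartrate (the sense that turns (E)-cinnamyl alcohols into (2S,3S)-epoxy alcohols), and the titanium-bound epoxide 7 is then opened at its benzylic carbon C7 by the 9'-hydroxyl with inversion. The closest known reactions are the Katsuki–Sharpless epoxidation of (E)-2-substituted cinnamyl alcohols and the Ti(OiPr)4-assisted C3-selective opening of 2,3-epoxy alcohols by oxygen nucleophiles; running them in one flask on a dienediol is the untested part. Ring B closes by 5-endo opening of the epoxide (both epoxide carbons end up in the ring, the 4-exo alternative at C8 would give an oxetane), which is feasible because C7 bears the para-silyloxy aryl group and acquires benzylic cation character once titanium polarises the C7–O bond. C8 (S) is set by the tartrate (reagent control) and C7 (R) by the stereospecific anti opening of the epoxide derived from the (E)-alkene, which places the C7 aryl group cis to the C8 hydroxyl. The step needs enantioface selectivity, mono-oxidation and opening at C7: the two allylic alcohol units of 6 are homotopic through its twofold axis and so lead to the same enantiomer, the alkene left in 8 flanks a tertiary carbinol that this complex epoxidises only slowly, and the non-protic chelating titanium conditions favour benzylic C7 opening over ionisation of the allylic C8–O bond.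

**Step 6**
Reactants: 8 (2R,3S,4Z)-2-Ar-4-(Ar-methylidene)-3-(hydroxymethyl)oxolan-3-ol
Product: 9 (1S,2R,5S,6R)-2,6-di-Ar-5-iodo-3,7-dioxabicyclo[3.3.0]octan-1-ol
Conditions: N-iodosuccinimide (1.2 equiv), NaHCO3, MeCN, 0 °C, dark
Reagents that add atoms: N-iodosuccinimide, O=C1CCC(=O)N1I
Why: Iodoetherification of a homoallylic alcohol in the 5-endo-trig mode: the iodonium ion of the electron-rich exocyclic styrene is opened by the C9 hydroxyl at the benzylic carbon C7' (Markovnikov), which closes ring A, and anti addition across the (Z)-alkene puts iodine on C8' cis to the C8 hydroxyl (the only arrangement a cis-fused bicycle allows) and the C7' aryl group on the exo face.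

**Step 7**
Reactants: 9 (1S,2R,5S,6R)-2,6-di-Ar-5-iodo-3,7-dioxabicyclo[3.3.0]octan-1-ol
Product: 10 (1S,2R,5R,6S)-2,6-di-Ar-3,7-dioxabicyclo[3.3.0]octan-1-ol
Conditions: Bu3SnH (1.5 equiv), Et3B (0.2 equiv), air, toluene, 0 °C
Reagents that add atoms: none
Why: Radical dehalogenation with Bu3SnH: the tertiary C8' radical sits at the fusion of two five-membered rings and can take up hydrogen only cis to the C8 hydroxyl because a trans-fused 3,7-dioxabicyclo[3.3.0]octane is too strained, which sets C8' as (R), while the low temperature and a concentrated hydride donor guard against elimination and 1,2-aryl shift.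

**Step 8**
Reactants: 10 (1S,2R,5R,6S)-2,6-di-Ar-3,7-dioxabicyclo[3.3.0]octan-1-ol
Product: 11 8-hydroxypinoresinol, (1S,2R,5R,6S)-2,6-bis(4-hydroxy-3-methoxyphenyl)-3,7-dioxabicyclo[3.3.0]octan-1-ol
Conditions: Bu4NF (2.2 equiv), AcOH (2.2 equiv), THF, 0 °C
Reagents that add atoms: none
Why: Fluoride-induced desilylation of the two aryl silyl ethers is fast under acetic acid-buffered conditions that should leave the benzylic ethers, the tertiary alcohol and all four stereocentres untouched.

**Compound list**

1 | vanillin (4-hydroxy-3-methoxybenzaldehyde) | COc1cc(C=O)ccc1O | starting material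
2 | 4-(tert-butyldimethylsilyloxy)-3-methoxybenzaldehyde | COc1cc(C=O)ccc1O[Si](C)(C)C(C)(C)C | intermediate
3 | ethyl bromo(triphenylphosphoranylidene)acetate | CCOC(=O)C(Br)=P(c1ccccc1)(c1ccccc1)c1ccccc1 | starting material
4 | ethyl (2Z)-2-bromo-3-[4-(tert-butyldimethylsilyloxy)-3-methoxyphenyl]prop-2-enoate | CCOC(=O)/C(Br)=C/c1ccc(O[Si](C)(C)C(C)(C)C)c(OC)c1 | intermediate
5 | diethyl (2E,3E)-2,3-bis{[4-(tert-butyldimethylsilyloxy)-3-methoxyphenyl]methylidene}butanedioate | CCOC(=O)/C(=C/c1ccc(O[Si](C)(C)C(C)(C)C)c(OC)c1)/C(C(=O)OCC)=C\c1ccc(O[Si](C)(C)C(C)(C)C)c(OC)c1 | intermediate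
6 | (2E,3E)-2,3-bis{[4-(tert-butyldimethylsilyloxy)-3-methoxyphenyl]methylidene}butane-1,4-diol | OC/C(=C/c1ccc(O[Si](C)(C)C(C)(C)C)c(OC)c1)/C(CO)=C\c1ccc(O[Si](C)(C)C(C)(C)C)c(OC)c1 | intermediate
7 | {(2S,3S)-3-Ar-2-[(1Z)-1-Ar-3-hydroxyprop-1-en-2-yl]oxiran-2-yl}methanol, the monoepoxide formed and consumed in step 5 (alkene geometry as in 6, descriptor now Z) | OC[C@@]1(O[C@H]1c2ccc(O[Si](C)(C)C(C)(C)C)c(OC)c2)/C(CO)=C\c1ccc(O[Si](C)(C)C(C)(C)C)c(OC)c1 | intermediate
8 | (2R,3S,4Z)-2-Ar-4-(Ar-methylidene)-3-(hydroxymethyl)oxolan-3-ol (ring B; C2 = C7, C3 = C8; C7 aryl cis to the C8 hydroxyl) | OC[C@]1(O)[C@@H](c2ccc(O[Si](C)(C)C(C)(C)C)c(OC)c2)OC/C1=C/c1ccc(O[Si](C)(C)C(C)(C)C)c(OC)c1 | intermediate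
9 | (1S,2R,5S,6R)-2,6-di-Ar-5-iodo-3,7-dioxabicyclo[3.3.0]octan-1-ol (iodine on C8' cis to the C8 hydroxyl, both aryl groups exo) | COc1cc([C@H]2OC[C@]3(O)[C@@H](c4ccc(O[Si](C)(C)C(C)(C)C)c(OC)c4)OC[C@]23I)ccc1O[Si](C)(C)C(C)(C)C | intermediate
10 | (1S,2R,5R,6S)-2,6-di-Ar-3,7-dioxabicyclo[3.3.0]octan-1-ol (bis-silyl ether of the target) | COc1cc([C@H]2OC[C@]3(O)[C@@H](c4ccc(O[Si](C)(C)C(C)(C)C)c(OC)c4)OC[C@H]23)ccc1O[Si](C)(C)C(C)(C)C | intermediate
11 | 8-hydroxypinoresinol, (1S,2R,5R,6S)-2,6-bis(4-hydroxy-3-methoxyphenyl)-3,7-dioxabicyclo[3.3.0]octan-1-ol | COc1cc([C@H]2OC[C@]3(O)[C@@H](c4ccc(O)c(OC)c4)OC[C@H]23)ccc1O | target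

**Totals**

Total step count: 8. Longest linear sequence: 8 steps (1 to 11).

**Steps most likely to fail**

Step 5 (the proposed new method). Both hydroxyls of the 1,4-diol may bind the same titanium centre, displacing tartrate or blocking the peroxide site, so that rate and face selectivity fall. Free isopropanol may also open the benzylic epoxide before the 9'-hydroxyl does. The fallback uses known chemistry, sets out from 6 and returns at 8. Diol 6 is monosilylated with Et3SiCl and imidazole (1 equiv, CH2Cl2, −78 °C, unreacted 6 recycled) to (2E,3E)-2,3-bis(Ar-methylidene)-4-(triethylsilyloxy)butan-1-ol F1, which is an ordinary single allylic alcohol. Catalytic Katsuki–Sharpless epoxidation (Ti(OiPr)4 10 mol %, L-(+)-DIPT 14 mol %, tBuOOH, 4 Å molecular sieves, CH2Cl2, −25 °C) should then give {(2S,3S)-3-Ar-2-[(1Z)-1-Ar-3-(triethylsilyloxy)prop-1-en-2-yl]oxiran-2-yl}methanol F2, which is not stored. PPTS in MeOH–CH2Cl2 at 0 °C removes the triethylsilyl group while the aryl silyl ethers stay. The freed 9'-hydroxyl closes ring B by acid-catalysed 5-endo opening of the aryl epoxide, passing through 7 to 8, where the route resumes.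

Step 6. The iodonium ion may collapse to an open benzylic cation, which would erode the exo selectivity at C7', and the tertiary iodide may lose HI during isolation. The fallback sets out from 8 and returns at 10, replacing steps 6 and 7. It is a Mukaiyama-type hydrogen-atom-transfer hydroalkoxylation with Co(salen) (N,N'-ethylenebis(salicylideneiminato)cobalt, divalent cobalt, 5 mol %), N-fluoro-2,4,6-trimethylpyridinium tetrafluoroborate and PhSiH3 in PhCF3 at room temperature. Hydrogen-atom transfer to C8' gives the benzylic C7' radical, oxidation gives the cation, and the C9 hydroxyl closes ring A directly. Only the C8' epimer with hydrogen cis to the C8 hydroxyl can cyclise. No halide intermediate and no compound outside the list arises on this path (F0).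

Step 3. Adventitious protons may cause hydrodebromination of the alkenylnickel intermediate, or the alkene geometry may partly scramble, either of which would lower the supply of the (E,E)-diester. The fallback sets out from 4 and returns at 5. Half of 4 is converted by Miyaura borylation (PdCl2(PPh3)2, PPh3, B2pin2, KOPh, toluene, 50 °C) into ethyl (2E)-3-Ar-2-(4,4,5,5-tetramethyl-1,3,2-dioxaborolan-2-yl)prop-2-enoate F3. Suzuki–Miyaura coupling of this boronate with the other half of 4 (Pd(PPh3)4, K3PO4, THF–H2O, 45 °C) then forms the C8–C8' bond with retention at both alkenes to give 5.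

**Further compounds**

F1 | step 5 | (2E,3E)-2,3-bis(Ar-methylidene)-4-(triethylsilyloxy)butan-1-ol | OC/C(=C/c1ccc(O[Si](C)(C)C(C)(C)C)c(OC)c1)/C(CO[Si](CC)(CC)CC)=C\c1ccc(O[Si](C)(C)C(C)(C)C)c(OC)c1
F2 | step 5 | {(2S,3S)-3-Ar-2-[(1Z)-1-Ar-3-(triethylsilyloxy)prop-1-en-2-yl]oxiran-2-yl}methanol | OC[C@@]1(O[C@H]1c2ccc(O[Si](C)(C)C(C)(C)C)c(OC)c2)/C(CO[Si](CC)(CC)CC)=C\c1ccc(O[Si](C)(C)C(C)(C)C)c(OC)c1
F0 | step 6 | none | none
F3 | step 3 | ethyl (2E)-3-Ar-2-(4,4,5,5-tetramethyl-1,3,2-dioxaborolan-2-yl)prop-2-enoate | CCOC(=O)/C(B1OC(C)(C)C(C)(C)O1)=C/c1ccc(O[Si](C)(C)C(C)(C)C)c(OC)c1
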